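**Plan**
- Retrosynthesis: the acid chain is traced back to a C2-symmetric bis-lactone (one lactone C–O bond cut). The two C2–C(lactone) bonds are then cut (vinylogous Michael), leaving an achiral 6,6'-bichromone, which is cut at C4a–C5 and C4a'–C5'.
- Enabling feature: each benzene ring (C4a, C5, C6, C7, C8, C8a) has oxygen at C5 and C8a on either side of the acyl-bearing C4a, and C7 carries no oxygen. The C6–C6' biaryl bond is the α,α'-bond of a succinate whose two carboxyl carbons become C5 and C5'.
- Forward: the pyranone ring comes first (acetylacetone plus oxalate), then a tetrahydrofuran bis-acetal from the furan diester, then the two C7–C8 bonds by a double vinylogous Mukaiyama reaction. Both benzene rings close in one operation; the two butenolides are then attached and reduced, and one lactone is opened.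
- Stereochemistry: C2/C2' and the lactone carbinol carbons come from a catalyst-controlled vinylogous Michael addition. The methyl-bearing carbons come from hydrogenation anti to the chromanone carbon. The biaryl axis is not a stereo element.

Key step: step 6

Assumption: the target is read as 2S,2'S at the chromanone carbons with a (2R,3S)-lactone on one half and the matching (3S,4R)-hydroxy acid on the other, so both halves are of one stereochemical series; the axis (ortho OH and H only) is taken as freely rotating, and the (S,S)-ligand is taken to give the 2S series (its mirror image is used if a test run shows the opposite sense).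

**Step 1**
Reactants: 1 acetylacetone; 2 dimethyl oxalate
Product: 4 methyl 6-methyl-4-oxo-4H-pyran-2-carboxylate, via triketo ester 3 (not isolated)
Conditions: LiN(iPr)2 (commercial solution, 3.0 equiv), THF, −78 → 0 °C; inverse addition to (CO2Me)2 (1.5 equiv), −78 °C; then HCl, MeOH, 60 °C
Reagents that add atoms: none
Why: Claisen acylation of the acetylacetone dianion at its terminal carbon gives the 1,3,5-triketo ester, which cyclodehydrates under acid to the 4-pyranone (classical γ-pyrone synthesis).

**Step 2**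
Reactants: 4 methyl 6-methyl-4-oxo-4H-pyran-2-carboxylate
Product: 5 methyl 4-[(tert-butyldimethylsilyl)oxy]-6-methylidene-6H-pyran-2-carboxylate
Conditions: TBSOTf (1.2 equiv), Et3N (1.5 equiv), CH2Cl2, 0 °C; pentane, filtration under Ar, used crude
Reagents that add atoms: tert-butyldimethylsilyl trifluoromethanesulfonate, CC(C)(C)[Si](C)(C)OS(=O)(=O)C(F)(F)F
Why: Soft enolisation, in which O-silylation of the pyranone carbonyl gives a 4-silyloxypyrylium ion whose 6-methyl group is acidic enough for Et3N, should give the cross-conjugated silyl dienol ether (vinylogous silyl enol ether formation).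

**Step 3**
Reactants: 6 dimethyl furan-3,4-dicarboxylate
Product: 7 dimethyl 2,5-dimethoxy-2,5-dihydrofuran-3,4-dicarboxylate
Conditions: graphite anode, Ni cathode, undivided cell, MeOH, H2SO4 (cat., electrolyte), −15 °C, constant current
Reagents that add atoms: methanol, CO
Why: Anodic 2,5-dimethoxylation of a furan (two-electron oxidation with methanol capture at both α-carbons) tolerates ester substituents as it does for furoates; the cis/trans mixture is of no consequence.

**Step 4**
Reactants: 7 dimethyl 2,5-dimethoxy-2,5-dihydrofuran-3,4-dicarboxylate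
Product: 8 dimethyl 2,5-dimethoxytetrahydrofuran-3,4-dicarboxylate
Conditions: H2 (10 bar), Raney Ni, MeOH, 25 °C
Reagents that add atoms: none
Why: Heterogeneous syn-hydrogenation of the electron-poor maleate-type alkene under neutral conditions should leave the acetal C–O bonds intact, as in the preparation of 2,5-dimethoxytetrahydrofurans; the stereoisomer mixture is carried on.

**Step 5**
Reactants: 8 dimethyl 2,5-dimethoxytetrahydrofuran-3,4-dicarboxylate; 5 methyl 4-[(tert-butyldimethylsilyl)oxy]-6-methylidene-6H-pyran-2-carboxylate (2.5 equiv)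
Product: 9 dimethyl 2,5-bis{[6-(methoxycarbonyl)-4-oxo-4H-pyran-2-yl]methyl}tetrahydrofuran-3,4-dicarboxylate
Conditions: TMSOTf (0.3 equiv), CH2Cl2, −78 → −30 °C; aq. NaHCO3
Reagents that add atoms: none
Why: Twofold vinylogous Mukaiyama addition, in which each acetal carbon ionises to an oxocarbenium ion that is captured by the exocyclic methylene of the dienol ether with regeneration of the 4-pyranone, should form both C–C bonds; no amine base is present so the ester-bearing oxocarbenium ion is not deprotonated, and the diastereomer mixture is used as such.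

**Step 6**
Reactants: 9 dimethyl 2,5-bis{[6-(methoxycarbonyl)-4-oxo-4H-pyran-2-yl]methyl}tetrahydrofuran-3,4-dicarboxylate
Product: 12 dimethyl 5,5'-dihydroxy-4,4'-dioxo-4H,4'H-[6,6'-bichromene]-2,2'-dicarboxylate, via ring-opened hydroxy chromone 10 (not isolated), via hydroxy diketone 11 (not isolated)
Conditions: LiN(SiMe3)2 (6 equiv), THF, −78 → 25 °C; then 2 M HCl, THF, 40 °C
Reagents that add atoms: none
Why: Proposed new method: LiN(SiMe3)2 removes a proton from the exocyclic CH2 of one pyranone, the dienolate attacks the neighbouring ester through ring carbon C4a (Claisen condensation), and the vinylogous β-diketone loses the ring oxygen from C7 by E1cB and tautomerises to the first phenol; the second arm repeats the Claisen closure and the remaining C7'–OH leaves as water on acidification, which aromatises the second ring. The closest known reaction types are the base-induced Claisen and aldol cyclisation–aromatisation of polyketide chains masked as pyranones and the vinylogous reactivity of 2-alkyl-4-pyranone dienolates. Each carbocycle closes in a 6-(enolexo)-exo-trig mode, C4a onto the ester carbon that becomes C5. No stereocentre is formed and the four of 9 are destroyed, so the diastereomer mixture converges on one product. The step needs C-acylation at C4a and not at the exocyclic carbon or at oxygen: the exocyclic carbon could only close a four-membered ring on the adjacent ester or a strained bridged ring on the remote one, while every productive intermediate is drained irreversibly by aromatisation. Opening of the tetrahydrofuran before the Claisen step is limited by the much higher acidity of the pyranyl CH2 compared with the succinate α-hydrogens.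

**Step 7**
Reactants: 12 dimethyl 5,5'-dihydroxy-4,4'-dioxo-4H,4'H-[6,6'-bichromene]-2,2'-dicarboxylate
Product: 13 dimethyl 5,5'-bis(benzyloxy)-4,4'-dioxo-4H,4'H-[6,6'-bichromene]-2,2'-dicarboxylate
Conditions: BnBr (2.5 equiv), K2CO3 (3 equiv), DMF, 50 °C
Reagents that add atoms: benzyl bromide, BrCc1ccccc1
Why: Williamson etherification masks the chelated phenols, which would otherwise quench the basic zinc catalyst of the next step, with a group that is removed by the hydrogenation of step 9 at no extra cost.

**Step 8**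
Reactants: 13 dimethyl 5,5'-bis(benzyloxy)-4,4'-dioxo-4H,4'H-[6,6'-bichromene]-2,2'-dicarboxylate; 14 4-methylfuran-2(5H)-one (3 equiv)
Product: 15 dimethyl (2S,2'S)-5,5'-bis(benzyloxy)-2,2'-bis[(2R)-3-methyl-5-oxo-2,5-dihydrofuran-2-yl]-4,4'-dioxo-[6,6'-bichromane]-2,2'-dicarboxylate
Conditions: Et2Zn (40 mol%), (S,S)-ProPhenol ligand (20 mol%), 4 Å MS, THF, 25 °C
Reagents that add atoms: none
Why: Direct catalytic asymmetric vinylogous Michael addition of a butenolide to a 2-ester chromone should apply to each half: the zinc dienolate of 14 adds through its γ-carbon to C2 of the chromone held on the second zinc of the dinuclear catalyst, which fixes the face at C2 (S) and, through the relative orientation of the two partners, the butenolide carbon (R). Two independent catalyst-controlled additions enrich the C2-symmetric isomer statistically, and the unsymmetrical diastereomer is removed by chromatography.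

**Step 9**
Reactants: 15 dimethyl (2S,2'S)-5,5'-bis(benzyloxy)-2,2'-bis[(2R)-3-methyl-5-oxo-2,5-dihydrofuran-2-yl]-4,4'-dioxo-[6,6'-bichromane]-2,2'-dicarboxylate
Product: 16 dimethyl (2S,2'S)-5,5'-dihydroxy-2,2'-bis[(2R,3S)-3-methyl-5-oxooxolan-2-yl]-4,4'-dioxo-[6,6'-bichromane]-2,2'-dicarboxylate
Conditions: H2 (5 bar), Pd/C (10 wt%), EtOAc, 25 °C
Reagents that add atoms: none
Why: Heterogeneous hydrogenation delivers H2 to each butenolide C=C from the face opposite the quaternary chromanone carbon, which places the methyl group cis to it (3S), and the same catalyst removes both benzyl ethers by hydrogenolysis.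

**Step 10**
Reactants: 16 dimethyl (2S,2'S)-5,5'-dihydroxy-2,2'-bis[(2R,3S)-3-methyl-5-oxooxolan-2-yl]-4,4'-dioxo-[6,6'-bichromane]-2,2'-dicarboxylate
Product: 17 (3S,4R)-4-hydroxy-4-[(2S)-5-hydroxy-6-{(2S)-5-hydroxy-2-(methoxycarbonyl)-2-[(2R,3S)-3-methyl-5-oxooxolan-2-yl]-4-oxochroman-6-yl}-2-(methoxycarbonyl)-4-oxochroman-2-yl]-3-methylbutanoic acid
Conditions: LiOH·H2O (3.0 equiv, two held by the phenols), THF/H2O 3:1, 0 °C; then 1 M HCl to pH 4, 0 °C, cold extraction, reverse-phase chromatography
Reagents that add atoms: lithium hydroxide, [Li+].[OH-]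
Why: Saponification should open one unhindered γ-lactone in preference to the methyl esters on quaternary carbons, while the phenoxides formed first disfavour retro-oxa-Michael opening of the chromanones; no stereocentre is touched, a statistical product distribution is expected so recovered 16 is recycled, and the acid is isolated cold at pH 4 to avoid relactonisation.

**Compound list**
1 | acetylacetone (pentane-2,4-dione) | CC(=O)CC(C)=O | starting material
2 | dimethyl oxalate | COC(=O)C(=O)OC | starting material
3 | methyl 2,4,6-trioxoheptanoate (triketo ester, present as its lithium enolate) | COC(=O)C(=O)CC(=O)CC(C)=O | intermediate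
4 | methyl 6-methyl-4-oxo-4H-pyran-2-carboxylate | COC(=O)C1=CC(=O)C=C(C)O1 | intermediate
5 | methyl 4-[(tert-butyldimethylsilyl)oxy]-6-methylidene-6H-pyran-2-carboxylate | COC(=O)C1=CC(O[Si](C)(C)C(C)(C)C)=CC(=C)O1 | intermediate
6 | dimethyl furan-3,4-dicarboxylate | COC(=O)c1cocc1C(=O)OC | starting material
7 | dimethyl 2,5-dimethoxy-2,5-dihydrofuran-3,4-dicarboxylate (cis/trans mixture) | COC1OC(OC)C(C(=O)OC)=C1C(=O)OC | intermediate
8 | dimethyl 2,5-dimethoxytetrahydrofuran-3,4-dicarboxylate (stereoisomer mixture) | COC1OC(OC)C(C(=O)OC)C1C(=O)OC | intermediate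
9 | dimethyl 2,5-bis{[6-(methoxycarbonyl)-4-oxo-4H-pyran-2-yl]methyl}tetrahydrofuran-3,4-dicarboxylate (diastereomer mixture) | COC(=O)C1=CC(=O)C=C(CC2OC(CC3=CC(=O)C=C(C(=O)OC)O3)C(C(=O)OC)C2C(=O)OC)O1 | intermediate
10 | methyl 5-hydroxy-6-{3-hydroxy-1-methoxy-4-[6-(methoxycarbonyl)-4-oxo-4H-pyran-2-yl]-1-oxobutan-2-yl}-4-oxo-4H-chromene-2-carboxylate (ring-opened hydroxy chromone) | COC(=O)C1=CC(=O)c2c(O)c(C(C(=O)OC)C(O)CC3=CC(=O)C=C(C(=O)OC)O3)ccc2O1 | intermediate
11 | methyl 7-hydroxy-6-[5-hydroxy-2-(methoxycarbonyl)-4-oxo-4H-chromen-6-yl]-4,5-dioxo-5,6,7,8-tetrahydro-4H-chromene-2-carboxylate (hydroxy diketone) | COC(=O)C1=CC(=O)c2c(O)c(C3C(O)CC4=C(C3=O)C(=O)C=C(C(=O)OC)O4)ccc2O1 | intermediate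
12 | dimethyl 5,5'-dihydroxy-4,4'-dioxo-4H,4'H-[6,6'-bichromene]-2,2'-dicarboxylate | COC(=O)C1=CC(=O)c2c(O)c(-c3ccc4OC(C(=O)OC)=CC(=O)c4c3O)ccc2O1 | intermediate
13 | dimethyl 5,5'-bis(benzyloxy)-4,4'-dioxo-4H,4'H-[6,6'-bichromene]-2,2'-dicarboxylate | COC(=O)C1=CC(=O)c2c(OCc3ccccc3)c(-c4ccc5OC(C(=O)OC)=CC(=O)c5c4OCc6ccccc6)ccc2O1 | intermediate
14 | 4-methylfuran-2(5H)-one | CC1=CC(=O)OC1 | starting material
15 | dimethyl (2S,2'S)-5,5'-bis(benzyloxy)-2,2'-bis[(2R)-3-methyl-5-oxo-2,5-dihydrofuran-2-yl]-4,4'-dioxo-[6,6'-bichromane]-2,2'-dicarboxylate | COC(=O)[C@@]1([C@@H]5OC(=O)C=C5C)CC(=O)c2c(ccc(-c3ccc4c(c3OCc7ccccc7)C(=O)C[C@@](C(=O)OC)([C@@H]6OC(=O)C=C6C)O4)c2OCc8ccccc8)O1 | intermediate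
16 | dimethyl (2S,2'S)-5,5'-dihydroxy-2,2'-bis[(2R,3S)-3-methyl-5-oxooxolan-2-yl]-4,4'-dioxo-[6,6'-bichromane]-2,2'-dicarboxylate | COC(=O)[C@@]1([C@@H]5OC(=O)C[C@@H]5C)CC(=O)c2c(ccc(-c3ccc4c(c3O)C(=O)C[C@@](C(=O)OC)([C@@H]6OC(=O)C[C@@H]6C)O4)c2O)O1 | intermediate
17 | (3S,4R)-4-hydroxy-4-[(2S)-5-hydroxy-6-{(2S)-5-hydroxy-2-(methoxycarbonyl)-2-[(2R,3S)-3-methyl-5-oxooxolan-2-yl]-4-oxochroman-6-yl}-2-(methoxycarbonyl)-4-oxochroman-2-yl]-3-methylbutanoic acid | COC(=O)[C@@]1([C@H](O)[C@@H](C)CC(=O)O)CC(=O)c2c(ccc(-c3ccc4c(c3O)C(=O)C[C@@](C(=O)OC)([C@@H]3OC(=O)C[C@@H]3C)O4)c2O)O1 | target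

**Totals**
Total step count: 10. Longest linear sequence: 8 steps (6 → 7 → 8 → 9 → 12 → 13 → 15 → 16 → 17; the branch from 1 is equally long).

**Steps most likely to fail**

Step 6. The tetrahydrofuran may open by β-elimination from an ester enolate before the first Claisen closure, acylation may stop after one ring, or the pyranone esters may be attacked by methoxide. The fallback gives up the succinate logic for a biaryl coupling and sets out from 2. Claisen condensation of 2 with commercial 2',6'-dihydroxyacetophenone F1 (NaOMe, MeOH; then HCl, MeOH) gives methyl 5-hydroxy-4-oxo-4H-chromene-2-carboxylate F2. Iodination with benzyltrimethylammonium dichloroiodate and CaCO3 in CH2Cl2/MeOH, directed to C6 by the chelated hydroxyl as in 5-hydroxyflavones, gives methyl 5-hydroxy-6-iodo-4-oxo-4H-chromene-2-carboxylate F3; any C8 iodide is removed by chromatography. Stannylation with (Bu3Sn)2 and Pd(PPh3)4 gives methyl 5-hydroxy-4-oxo-6-(tributylstannyl)-4H-chromene-2-carboxylate F4. Oxidative homocoupling of the stannane with CuCl in DMA under air then gives 12, where the route is rejoined.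

Step 8. Facial selectivity at C2 may be poor, the relative orientation of the partners may give the wrong butenolide configuration, or the second addition may stall on the hindered dimer. The fallback replaces catalyst control by a substrate-controlled racemic addition with resolution and sets out from 12 and 14. Silylation of 14 (TMSOTf, Et3N) gives 4-methyl-2-(trimethylsilyloxy)furan F5. Activation of 12 with iPr2Si(OTf)2 and 2,6-lutidine in CH2Cl2, addition of F5 in the same flask (vinylogous Mukaiyama–Michael addition to the siloxybenzopyrylium ions) and work-up with Et3N·3HF give dimethyl 5,5'-dihydroxy-2,2'-bis(3-methyl-5-oxo-2,5-dihydrofuran-2-yl)-4,4'-dioxo-[6,6'-bichromane]-2,2'-dicarboxylate as a stereoisomer mixture F6. Chromatography followed by preparative HPLC on a chiral stationary phase gives dimethyl (2S,2'S)-5,5'-dihydroxy-2,2'-bis[(2R)-3-methyl-5-oxo-2,5-dihydrofuran-2-yl]-4,4'-dioxo-[6,6'-bichromane]-2,2'-dicarboxylate F7. Hydrogenation of F7 (H2, Pd/C, EtOAc) gives 16, where the route is rejoined.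

Step 5. The ester-bearing oxocarbenium ion may lose its acidic α-proton and aromatise to the furan before the electron-poor dienol ether captures it, or the second substitution may not follow the first. The fallback runs the C–C bond formation at the alcohol oxidation level, where the cation has no acidifying ester, and sets out from 8. Reduction of 8 (LiAlH4, THF, 0 °C) gives (2,5-dimethoxytetrahydrofuran-3,4-diyl)dimethanol F8. Silylation (TBSCl, imidazole, DMF) gives 3,4-bis{[(tert-butyldimethylsilyl)oxy]methyl}-2,5-dimethoxytetrahydrofuran F9. The Mukaiyama reaction of F9 with 5 (TMSOTf, CH2Cl2, −78 °C) gives dimethyl 6,6'-{[3,4-bis({[tert-butyl(dimethyl)silyl]oxy}methyl)oxolane-2,5-diyl]bis(methylene)}bis(4-oxo-4H-pyran-2-carboxylate) F10. Oxidation with CrO3 and H2SO4 in acetone, which cleaves the primary silyl ethers and oxidises the alcohols in one operation, gives 2,5-bis{[6-(methoxycarbonyl)-4-oxo-4H-pyran-2-yl]methyl}oxolane-3,4-dicarboxylic acid F11. Esterification with Me3SiCHN2 in MeOH/toluene returns 9.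

**Further compounds**
F1 | step 6 | 2',6'-dihydroxyacetophenone (commercial) | CC(=O)c1c(O)cccc1O
F2 | step 6 | methyl 5-hydroxy-4-oxo-4H-chromene-2-carboxylate | COC(=O)C1=CC(=O)c2c(O)cccc2O1
F3 | step 6 | methyl 5-hydroxy-6-iodo-4-oxo-4H-chromene-2-carboxylate | COC(=O)C1=CC(=O)c2c(O)c(I)ccc2O1
F4 | step 6 | methyl 5-hydroxy-4-oxo-6-(tributylstannyl)-4H-chromene-2-carboxylate | CCCC[Sn](CCCC)(CCCC)c1ccc2OC(C(=O)OC)=CC(=O)c2c1O
F5 | step 8 | 4-methyl-2-(trimethylsilyloxy)furan | Cc1coc(O[Si](C)(C)C)c1
F6 | step 8 | dimethyl 5,5'-dihydroxy-2,2'-bis(3-methyl-5-oxo-2,5-dihydrofuran-2-yl)-4,4'-dioxo-[6,6'-bichromane]-2,2'-dicarboxylate (stereoisomer mixture) | COC(=O)C1(C2OC(=O)C=C2C)CC(=O)c2c(O)c(-c3ccc4OC(C(=O)OC)(C5OC(=O)C=C5C)CC(=O)c4c3O)ccc2O1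
F7 | step 8 | dimethyl (2S,2'S)-5,5'-dihydroxy-2,2'-bis[(2R)-3-methyl-5-oxo-2,5-dihydrofuran-2-yl]-4,4'-dioxo-[6,6'-bichromane]-2,2'-dicarboxylate | COC(=O)[C@@]1([C@@H]5OC(=O)C=C5C)CC(=O)c2c(ccc(-c3ccc4c(c3O)C(=O)C[C@@](C(=O)OC)([C@@H]6OC(=O)C=C6C)O4)c2O)O1
F8 | step 5 | (2,5-dimethoxytetrahydrofuran-3,4-diyl)dimethanol | COC1OC(OC)C(CO)C1CO
F9 | step 5 | 3,4-bis{[(tert-butyldimethylsilyl)oxy]methyl}-2,5-dimethoxytetrahydrofuran | COC1OC(OC)C(CO[Si](C)(C)C(C)(C)C)C1CO[Si](C)(C)C(C)(C)C
F10 | step 5 | dimethyl 6,6'-{[3,4-bis({[tert-butyl(dimethyl)silyl]oxy}methyl)oxolane-2,5-diyl]bis(methylene)}bis(4-oxo-4H-pyran-2-carboxylate) | COC(=O)C1=CC(=O)C=C(CC2OC(CC3=CC(=O)C=C(C(=O)OC)O3)C(CO[Si](C)(C)C(C)(C)C)C2CO[Si](C)(C)C(C)(C)C)O1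
F11 | step 5 | 2,5-bis{[6-(methoxycarbonyl)-4-oxo-4H-pyran-2-yl]methyl}oxolane-3,4-dicarboxylic acid | COC(=O)C1=CC(=O)C=C(CC2OC(CC3=CC(=O)C=C(C(=O)OC)O3)C(C(=O)O)C2C(=O)O)O1
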